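**Plan**
Cuts, in order: the ring D aryl–alkenyl bond (Suzuki–Miyaura); the C7–C8 and C7'–C8' bonds (aldol) and the two phenol O–CH2 bonds that attach a glycolyl unit to ring B and to ring C; the C3–C3a bond of the dihydrofuran (ring contraction); the C2–ring C bond (conjugate arylation of a chromone).
Enabling feature: the five-membered ring O1–C2(ring C)–C3(CH2OH)–C3a–C7a fused to ring D is a 2-arylchroman-4-one short of one ring atom; when C4a moves from the carbonyl carbon C4 to C3, C4 leaves the ring and ends as the CH2OH carbon.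
Forward: the pyranone ring is closed first, ring C is added at C2, C3 is diazotised and light contracts the ring to the trans dihydrobenzofuran ester. The chain then grows outward from the ring C phenol (ring B unit, then ring A unit), each by O-alkylation with a chloroacetyl imide, aldol, reduction and inversion; the enal is attached last.
Stereochemistry: C2 from a chiral pyridine-oxazoline palladium catalyst; C3 by base equilibration to trans; C8 and C8' from the (R)-4-benzyloxazolidinone in two syn aldols; C7 and C7', first formed syn, are each inverted by a Mitsunobu reaction to erythro; the E alkene comes from an E-alkenylboronate.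

Key step: step 7

Assumption: by analogy with additions to simple chromones the (S)-ligand is taken to give the 2R flavanone; if the facial sense is the reverse, the (R)-ligand is used.
Locants and abbreviations: benzofuran numbering for the bicycle; 7, 8, 9 (ring A unit) and 7', 8', 9' (ring B unit) for the benzylic carbon, the ether-bearing carbon and the CH2O carbon of the side chains; MOM = methoxymethyl, TBS = tert-butyldimethylsilyl, TIPS = triisopropylsilyl, Bz = benzoyl, Xc = (R)-4-benzyl-2-oxooxazolidin-3-yl.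

**Route**

Step 1
Reactants: 1 2'-hydroxy-3'-methoxyacetophenone
Product: 2 5'-bromo-2'-hydroxy-3'-methoxyacetophenone
Conditions: N-bromosuccinimide, MeCN, 0 to 20 °C
Reagents that add atoms: N-bromosuccinimide, O=C1CCC(=O)N1Br
Why: Electrophilic aromatic bromination goes para to the free phenol, the only open position that is activated by OH and also meta to the acetyl group.

Step 2
Reactants: 2 5'-bromo-2'-hydroxy-3'-methoxyacetophenone
Product: 4 6-bromo-8-methoxy-4H-chromen-4-one, via enaminone 3 (not isolated)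
Conditions: Me2NCH(OMe)2, toluene, 100 °C; then conc. HCl, CH2Cl2, 40 °C
Reagents that add atoms: N,N-dimethylformamide dimethyl acetal, COC(OC)N(C)C
Why: Enaminone chromone synthesis: condensation at the methyl ketone, then acid-promoted addition–elimination of the phenol closes the pyranone.

Step 3
Reactants: 5 4-bromo-2,6-dimethoxyphenol
Product: 6 5-bromo-1,3-dimethoxy-2-(methoxymethoxy)benzene
Conditions: MOMCl, i-Pr2NEt, CH2Cl2, 0 to 20 °C
Reagents that add atoms: chloromethyl methyl ether, COCCl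
Why: O-alkylation of the phenol gives an acetal protecting group that tolerates organolithium, amide base, light and methoxide and is later removed by mild acid without hydrogenolysis, which the aryl bromide of ring D would not survive.

Step 4
Reactants: 6 5-bromo-1,3-dimethoxy-2-(methoxymethoxy)benzene
Product: 8 [3,5-dimethoxy-4-(methoxymethoxy)phenyl]boronic acid, via aryllithium 7 (not isolated)
Conditions: n-BuLi, THF, −78 °C; B(Oi-Pr)3, −78 to 20 °C; aq. HCl to pH 5, 0 °C
Reagents that add atoms: triisopropyl borate, CC(C)OB(OC(C)C)OC(C)C; water, O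
Why: Bromine–lithium exchange followed by trapping with a trialkyl borate and hydrolysis is the standard arylboronic acid synthesis.

Step 5
Reactants: 4 6-bromo-8-methoxy-4H-chromen-4-one; 8 [3,5-dimethoxy-4-(methoxymethoxy)phenyl]boronic acid
Product: 9 (2R)-6-bromo-2-[3,5-dimethoxy-4-(methoxymethoxy)phenyl]-8-methoxychroman-4-one
Conditions: Pd(OCOCF3)2 (5 mol %), (S)-4-tert-butyl-2-(pyridin-2-yl)-4,5-dihydrooxazole (6 mol %), NH4PF6 (30 mol %), H2O (5 equiv), ClCH2CH2Cl, air, 60 °C
Reagents that add atoms: none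
Why: Palladium-catalysed asymmetric conjugate addition of an arylboronic acid to a chromone (transmetalation, insertion of C2=C3 into the aryl–palladium bond, protonolysis of the palladium enolate, the metal staying divalent so that the aryl bromide is not touched); the tert-butyl group of the ligand blocks one face of the bound enone, so ring C is delivered to give 2R.

Step 6
Reactants: 9 (2R)-6-bromo-2-[3,5-dimethoxy-4-(methoxymethoxy)phenyl]-8-methoxychroman-4-one
Product: 12 (2S)-6-bromo-3-diazo-2-[3,5-dimethoxy-4-(methoxymethoxy)phenyl]-8-methoxychroman-4-one, via lithium enolate 10 (not isolated), via trifluoroacetyl ketone 11 (not isolated)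
Conditions: LiN(SiMe3)2, THF, −78 °C; CF3CO2CH2CF3, −78 °C; cold aq. HCl; crude 11, 4-AcNHC6H4SO2N3, Et3N, H2O (1 equiv), MeCN, 20 °C
Reagents that add atoms: 4-acetamidobenzenesulfonyl azide, CC(=O)Nc1ccc(cc1)S(=O)(=O)N=[N+]=[N-]; 2,2,2-trifluoroethyl trifluoroacetate, FC(F)(F)COC(=O)C(F)(F)F (its CF3CO group is carried only by 11)
Why: Detrifluoroacetylative diazo transfer (Regitz type): the kinetic enolate is C-acylated at −78 °C before it can expel the ring oxygen, and the 1,3-dicarbonyl compound then takes N2 from the sulfonyl azide with loss of the trifluoroacetyl group; C2 is spatially unchanged (the descriptor changes by priority only).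

Step 7
Reactants: 12 (2S)-6-bromo-3-diazo-2-[3,5-dimethoxy-4-(methoxymethoxy)phenyl]-8-methoxychroman-4-one
Product: 15 methyl (2R,3R)-5-bromo-2-[3,5-dimethoxy-4-(methoxymethoxy)phenyl]-7-methoxy-2,3-dihydrobenzofuran-3-carboxylate (trans), via ketene 13 (not isolated), via cis ester 14 (not isolated)
Conditions: hν (365 nm LED), degassed MeOH (0.01 M), 15 °C; then NaOMe (0.2 equiv), 20 °C
Reagents that add atoms: methanol, CO
Why: Photochemical Wolff rearrangement: excitation expels N2 while the aryl carbon C4a, anti-periplanar to the leaving nitrogen in the ring-locked s-Z diazo ketone, shifts from the carbonyl carbon to the diazo carbon, so C3–C3a forms as C4–C4a breaks and the former carbonyl carbon leaves the ring as a ketene that methanol traps as the ester. The closest known reaction type is the light-induced ring contraction of cyclic 2-diazo ketones in alcohols (2-diazo-1-tetralones to indane-1-carboxylates). The five-membered ring arises by this 1,2-shift, a contraction of the six-membered ring with extrusion of one carbon, not by an end-to-end cyclisation, so no Baldwin mode applies. C2 keeps its configuration because none of its bonds changes; C3 is first set by protonation of the ester enol and is then brought under thermodynamic control by catalytic NaOMe, which places the ester trans to the C2 aryl group. The selectivity needed is aryl shift over 1,2-hydride shift from C2 (flavone) and over O–H insertion; it is secured by the fixed s-Z geometry, by direct irradiation without metal or sensitiser, and by the aryl carbon being the only substituent on the carbonyl carbon.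

Step 8
Reactants: 15 methyl (2R,3R)-5-bromo-2-[3,5-dimethoxy-4-(methoxymethoxy)phenyl]-7-methoxy-2,3-dihydrobenzofuran-3-carboxylate
Product: 16 methyl (2R,3R)-5-bromo-2-(4-hydroxy-3,5-dimethoxyphenyl)-7-methoxy-2,3-dihydrobenzofuran-3-carboxylate
Conditions: conc. HCl (cat.), MeOH, 40 °C
Reagents that add atoms: none
Why: Acid-catalysed transacetalisation removes the MOM group as dimethoxymethane, while the methyl ester, the aryl bromide and the ring ether tolerate dilute methanolic acid.

Step 9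
Reactants: 16 methyl (2R,3R)-5-bromo-2-(4-hydroxy-3,5-dimethoxyphenyl)-7-methoxy-2,3-dihydrobenzofuran-3-carboxylate; 17 (R)-4-benzyl-3-(chloroacetyl)oxazolidin-2-one
Product: 18 (R)-4-benzyl-3-{[4-((2R,3R)-5-bromo-7-methoxy-3-(methoxycarbonyl)-2,3-dihydrobenzofuran-2-yl)-2,6-dimethoxyphenoxy]acetyl}oxazolidin-2-one
Conditions: K2CO3, NaI (0.1 equiv), MeCN, 20–40 °C
Reagents that add atoms: none
Why: Williamson O-alkylation of the phenoxide by the alpha-halo imide (Finkelstein activation by iodide) is faster than attack at the imide carbonyls and installs the future C8' and C9' together with the auxiliary.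

Step 10
Reactants: 18 the ring C aryloxyacetyl imide; 19 4-formyl-2,6-dimethoxyphenyl acetate
Product: 21 (R)-4-benzyl-3-[(2R,3S)-3-(4-acetoxy-3,5-dimethoxyphenyl)-3-hydroxy-2-{4-[(2R,3R)-5-bromo-7-methoxy-3-(methoxycarbonyl)-2,3-dihydrobenzofuran-2-yl]-2,6-dimethoxyphenoxy}propanoyl]oxazolidin-2-one, via boron enolate 20 (not isolated)
Conditions: Bu2BOTf, i-Pr2NEt, CH2Cl2, −78 to 0 °C; 19, −78 to 0 °C; pH 7 buffer, MeOH, 30 % H2O2, 0 °C
Reagents that add atoms: none
Why: Evans syn aldol: the Z dibutylboron enolate reacts through a chair Zimmerman–Traxler transition state whose enolate face is fixed by the (R)-benzyloxazolidinone, giving the 2R,3S adduct (8'R and, for now, 7'S), the methyl ester not being enolised under these conditions.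

Step 11
Reactants: 21 the first aldol adduct
Product: 22 (1S,2S)-2-{4-[(2R,3S)-5-bromo-3-(hydroxymethyl)-7-methoxy-2,3-dihydrobenzofuran-2-yl]-2,6-dimethoxyphenoxy}-1-(4-hydroxy-3,5-dimethoxyphenyl)propane-1,3-diol (7'S,8'S)
Conditions: LiBH4, THF, MeOH (3 equiv), 0 to 20 °C
Reagents that add atoms: none
Why: Borohydride reduction cleaves the imide to the primary alcohol with release of the auxiliary, reduces the C3 methyl ester to CH2OH and removes the aryl acetate in one operation, no stereocentre being affected.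

Step 12
Reactants: 22 the 7'S,8'S tetraol; 17 (R)-4-benzyl-3-(chloroacetyl)oxazolidin-2-one
Product: 23 the ring B aryloxyacetyl imide of 22: ring B O–CH2–C(=O)–Xc with 7'-OH, 9'-OH and the C3 CH2OH free
Conditions: K2CO3, NaI (0.1 equiv), DMF, 20 °C
Reagents that add atoms: none
Why: The same Williamson O-alkylation as in step 9; carbonate deprotonates only the phenol, so the three aliphatic hydroxyls need no protection.

Step 13
Reactants: 23 the ring B aryloxyacetyl imide triol
Product: 24 the bis-TBS ether of 23 (9'-OTBS and C3 CH2OTBS; 7'-OH free; 7'S,8'S)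
Conditions: TBSCl (2.3 equiv), imidazole, DMF, 0 °C
Reagents that add atoms: tert-butyldimethylsilyl chloride, CC(C)(C)[Si](C)(C)Cl
Why: Silylation with TBSCl and imidazole is selective for the two primary hydroxyls over the hindered secondary benzylic one.

Step 14
Reactants: 24 the bis-TBS ether with free 7'-OH
Product: 25 the 7'R benzoate of 24 (7'R,8'S, erythro)
Conditions: PPh3, i-PrO2CN=NCO2i-Pr, PhCO2H, THF, 0 to 20 °C
Reagents that add atoms: benzoic acid, O=C(O)c1ccccc1
Why: Mitsunobu reaction: SN2 displacement of the oxyphosphonium by benzoate inverts C7' to the erythro arrangement, and the benzoate then protects this oxygen during the second chain extension.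

Step 15
Reactants: 25 the 7'R benzoate imide; 26 4-formyl-2-methoxyphenyl acetate
Product: 28 the second syn aldol adduct: Xc–C(=O)–CH(O–ring B)–CH(OH)–(4-acetoxy-3-methoxyphenyl) with 2R,3S configuration and the rest as in 25, via boron enolate 27 (not isolated)
Conditions: Bu2BOTf, i-Pr2NEt, CH2Cl2, −78 to 0 °C; 26, −78 to 0 °C; pH 7 buffer, MeOH, 30 % H2O2, 0 °C
Reagents that add atoms: none
Why: Second Evans syn aldol under the same auxiliary control (8R and, for now, 7S); the benzoate, silyl ethers and aryl bromide are inert to Bu2BOTf and amine.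

Step 16
Reactants: 28 the second aldol adduct
Product: 29 the 7S,8S diol with free ring A phenol (7-OH, 9-OH and 4-OH of ring A free; 7'-OBz and both TBS ethers kept)
Conditions: NaBH4, THF/H2O (4:1), 0 to 20 °C
Reagents that add atoms: none
Why: NaBH4 in aqueous THF reductively removes the oxazolidinone and cleaves the activated aryl acetate but does not reduce the secondary alkyl benzoate.

Step 17
Reactants: 29 the 7S,8S diol phenol
Product: 30 the bis-TIPS ether of 29 (ring A O-TIPS and 9-OTIPS; 7-OH free)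
Conditions: TIPSCl (2.5 equiv), imidazole, DMF, 20 °C
Reagents that add atoms: triisopropylsilyl chloride, CC(C)[Si](Cl)(C(C)C)C(C)C
Why: The bulky silyl chloride silylates the phenol and the primary hydroxyl but not the secondary benzylic hydroxyl, and the aryl TIPS ether is chosen because it withstands the aqueous base of the later cross-coupling.

Step 18
Reactants: 30 the bis-TIPS ether with free 7-OH
Product: 31 the 7R,7'R bis-benzoate (7R,8S and 7'R,8'S)
Conditions: PPh3, i-PrO2CN=NCO2i-Pr, PhCO2H, THF, 0 to 20 °C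
Reagents that add atoms: benzoic acid, O=C(O)c1ccccc1
Why: Mitsunobu inversion at C7 as in step 14; with the ring A phenol silylated no quinone methide can form at this centre.

Step 19
Reactants: 31 the bis-benzoate
Product: 32 the 7R,7'R diol (7-OH and 7'-OH free; ring A O-TIPS, 9-OTIPS, 9'-OTBS, C3 CH2OTBS, ring D bromide)
Conditions: i-Bu2AlH (6 equiv), CH2Cl2, −78 °C; aq. potassium sodium tartrate
Reagents that add atoms: none
Why: Reductive ester cleavage removes both benzoates without base, so the aryl silyl ether stays on and no phenoxide is ever present beside a benzylic ester.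

Step 20
Reactants: 32 the aryl bromide diol; 33 (E)-2-(3,3-diethoxyprop-1-en-1-yl)-4,4,5,5-tetramethyl-1,3,2-dioxaborolane
Product: 35 the silyl-protected E-enal (target with ring A O-TIPS, 9-OTIPS, 9'-OTBS and C3 CH2OTBS), via diethyl acetal 34 (not isolated)
Conditions: PdCl2(dppf) (5 mol %), K3PO4, dioxane/H2O (5:1), 70 °C; then pyridinium p-toluenesulfonate, acetone/H2O, 20 °C
Reagents that add atoms: water, O
Why: Suzuki–Miyaura coupling (oxidative addition of the aryl bromide to zerovalent palladium, transmetalation of the E-alkenylboronate with retention of geometry, reductive elimination), followed by mild acid hydrolysis of the allylic acetal to the E-enal.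

Step 21
Reactants: 35 the silyl-protected E-enal
Product: 36 CNP0192639.1
Conditions: Bu4NF, AcOH (1:1), THF, 0 to 20 °C
Reagents that add atoms: none
Why: Fluoride-mediated desilylation removes the three alkyl silyl ethers and the aryl silyl ether, and buffering with acetic acid keeps the enal and the benzylic alcohols away from base.

**Compound list**

1 | 2'-hydroxy-3'-methoxyacetophenone | CC(=O)c1cccc(OC)c1O | starting material
2 | 5'-bromo-2'-hydroxy-3'-methoxyacetophenone | CC(=O)c1cc(Br)cc(OC)c1O | intermediate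
3 | (E)-1-(5-bromo-2-hydroxy-3-methoxyphenyl)-3-(dimethylamino)prop-2-en-1-one (enaminone, formed in the flask) | CN(C)/C=C/C(=O)c1cc(Br)cc(OC)c1O | intermediate
4 | 6-bromo-8-methoxy-4H-chromen-4-one | O=c1ccoc2c(OC)cc(Br)cc12 | intermediate
5 | 4-bromo-2,6-dimethoxyphenol | COc1cc(Br)cc(OC)c1O | starting material
6 | 5-bromo-1,3-dimethoxy-2-(methoxymethoxy)benzene | COCOc1c(OC)cc(Br)cc1OC | intermediate
7 | [3,5-dimethoxy-4-(methoxymethoxy)phenyl]lithium (formed in the flask) | [Li]c1cc(OC)c(OCOC)c(OC)c1 | intermediate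
8 | [3,5-dimethoxy-4-(methoxymethoxy)phenyl]boronic acid | COCOc1c(OC)cc(B(O)O)cc1OC | intermediate
9 | (2R)-6-bromo-2-[3,5-dimethoxy-4-(methoxymethoxy)phenyl]-8-methoxychroman-4-one | COCOc1c(OC)cc([C@@H]2Oc3c(OC)cc(Br)cc3C(=O)C2)cc1OC | intermediate
10 | lithium (2R)-6-bromo-2-[3,5-dimethoxy-4-(methoxymethoxy)phenyl]-8-methoxy-2H-chromen-4-olate (enolate of 9, formed in the flask) | COCOc1c(OC)cc([C@@H]2Oc3c(OC)cc(Br)cc3C(O[Li])=C2)cc1OC | intermediate
11 | (2R)-6-bromo-2-[3,5-dimethoxy-4-(methoxymethoxy)phenyl]-8-methoxy-3-(trifluoroacetyl)chroman-4-one (enolised, C3 undefined, crude) | COCOc1c(OC)cc([C@@H]2Oc3c(OC)cc(Br)cc3C(=O)C2C(=O)C(F)(F)F)cc1OC | intermediate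
12 | (2S)-6-bromo-3-diazo-2-[3,5-dimethoxy-4-(methoxymethoxy)phenyl]-8-methoxychroman-4-one | COCOc1c(OC)cc([C@@H]2Oc3c(OC)cc(Br)cc3C(=O)C2=[N+]=[N-])cc1OC | intermediate
13 | (2S)-5-bromo-2-[3,5-dimethoxy-4-(methoxymethoxy)phenyl]-7-methoxy-3-(oxomethylidene)-2,3-dihydrobenzofuran (ketene, formed in the flask) | COCOc1c(OC)cc([C@@H]2Oc3c(OC)cc(Br)cc3C2=C=O)cc1OC | intermediate
14 | methyl (2R,3S)-5-bromo-2-[3,5-dimethoxy-4-(methoxymethoxy)phenyl]-7-methoxy-2,3-dihydrobenzofuran-3-carboxylate (cis, formed in the flask) | COCOc1c(OC)cc([C@@H]2Oc3c(OC)cc(Br)cc3[C@@H]2C(=O)OC)cc1OC | intermediate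
15 | methyl (2R,3R)-5-bromo-2-[3,5-dimethoxy-4-(methoxymethoxy)phenyl]-7-methoxy-2,3-dihydrobenzofuran-3-carboxylate (trans) | COCOc1c(OC)cc([C@@H]2Oc3c(OC)cc(Br)cc3[C@H]2C(=O)OC)cc1OC | intermediate
16 | methyl (2R,3R)-5-bromo-2-(4-hydroxy-3,5-dimethoxyphenyl)-7-methoxy-2,3-dihydrobenzofuran-3-carboxylate | COc1cc([C@@H]2Oc3c(OC)cc(Br)cc3[C@H]2C(=O)OC)cc(OC)c1O | intermediate
17 | (R)-4-benzyl-3-(chloroacetyl)oxazolidin-2-one | O=C(CCl)N1[C@H](Cc2ccccc2)COC1=O | starting material
18 | (R)-4-benzyl-3-{[4-((2R,3R)-5-bromo-7-methoxy-3-(methoxycarbonyl)-2,3-dihydrobenzofuran-2-yl)-2,6-dimethoxyphenoxy]acetyl}oxazolidin-2-one | COc1cc([C@@H]2Oc3c(OC)cc(Br)cc3[C@H]2C(=O)OC)cc(OC)c1OCC(=O)N1[C@H](Cc2ccccc2)COC1=O | intermediate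
19 | 4-formyl-2,6-dimethoxyphenyl acetate | CC(=O)Oc1c(OC)cc(C=O)cc1OC | starting material
20 | Z dibutylboron enolate of 18 (formed in the flask) | CCCCB(CCCC)O/C(=C\Oc1c(OC)cc([C@@H]2Oc3c(OC)cc(Br)cc3[C@H]2C(=O)OC)cc1OC)N1[C@H](Cc2ccccc2)COC1=O | intermediate
21 | (R)-4-benzyl-3-[(2R,3S)-3-(4-acetoxy-3,5-dimethoxyphenyl)-3-hydroxy-2-{4-[(2R,3R)-5-bromo-7-methoxy-3-(methoxycarbonyl)-2,3-dihydrobenzofuran-2-yl]-2,6-dimethoxyphenoxy}propanoyl]oxazolidin-2-one | CC(=O)Oc1c(OC)cc([C@H](O)[C@H](C(=O)N2[C@H](Cc3ccccc3)COC2=O)Oc2c(OC)cc([C@@H]3Oc4c(OC)cc(Br)cc4[C@H]3C(=O)OC)cc2OC)cc1OC | intermediate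
22 | (1S,2S)-2-{4-[(2R,3S)-5-bromo-3-(hydroxymethyl)-7-methoxy-2,3-dihydrobenzofuran-2-yl]-2,6-dimethoxyphenoxy}-1-(4-hydroxy-3,5-dimethoxyphenyl)propane-1,3-diol | COc1cc([C@H](O)[C@H](CO)Oc2c(OC)cc([C@@H]3Oc4c(OC)cc(Br)cc4[C@H]3CO)cc2OC)cc(OC)c1O | intermediate
23 | (R)-4-benzyl-3-{[4-((1S,2S)-1,3-dihydroxy-2-{4-[(2R,3S)-5-bromo-3-(hydroxymethyl)-7-methoxy-2,3-dihydrobenzofuran-2-yl]-2,6-dimethoxyphenoxy}propyl)-2,6-dimethoxyphenoxy]acetyl}oxazolidin-2-one | COc1cc([C@H](O)[C@H](CO)Oc2c(OC)cc([C@@H]3Oc4c(OC)cc(Br)cc4[C@H]3CO)cc2OC)cc(OC)c1OCC(=O)N1[C@H](Cc2ccccc2)COC1=O | intermediate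
24 | 23 with 9'-OH and the C3 CH2OH as TBS ethers (7'S,8'S; 7'-OH free) | COc1cc([C@H](O)[C@H](CO[Si](C)(C)C(C)(C)C)Oc2c(OC)cc([C@@H]3Oc4c(OC)cc(Br)cc4[C@H]3CO[Si](C)(C)C(C)(C)C)cc2OC)cc(OC)c1OCC(=O)N1[C@H](Cc2ccccc2)COC1=O | intermediate
25 | 7'R benzoate of 24 (7'R,8'S) | COc1cc([C@@H](OC(=O)c2ccccc2)[C@H](CO[Si](C)(C)C(C)(C)C)Oc2c(OC)cc([C@@H]3Oc4c(OC)cc(Br)cc4[C@H]3CO[Si](C)(C)C(C)(C)C)cc2OC)cc(OC)c1OCC(=O)N1[C@H](Cc2ccccc2)COC1=O | intermediate
26 | 4-formyl-2-methoxyphenyl acetate | COc1cc(C=O)ccc1OC(C)=O | starting material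
27 | Z dibutylboron enolate of 25 (formed in the flask) | CCCCB(CCCC)O/C(=C\Oc1c(OC)cc([C@@H](OC(=O)c2ccccc2)[C@H](CO[Si](C)(C)C(C)(C)C)Oc2c(OC)cc([C@@H]3Oc4c(OC)cc(Br)cc4[C@H]3CO[Si](C)(C)C(C)(C)C)cc2OC)cc1OC)N1[C@H](Cc2ccccc2)COC1=O | intermediate
28 | second aldol adduct: (2R,3S)-3-(4-acetoxy-3-methoxyphenyl)-3-hydroxy-2-(ring B oxy)propanoyl imide of Xc, rest as 25 | COc1cc([C@H](O)[C@H](C(=O)N2[C@H](Cc3ccccc3)COC2=O)Oc2c(OC)cc([C@@H](OC(=O)c3ccccc3)[C@H](CO[Si](C)(C)C(C)(C)C)Oc3c(OC)cc([C@@H]4Oc5c(OC)cc(Br)cc5[C@H]4CO[Si](C)(C)C(C)(C)C)cc3OC)cc2OC)ccc1OC(C)=O | intermediate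
29 | 7S,8S diol with free ring A phenol, 7'R benzoate and two TBS ethers | COc1cc([C@H](O)[C@H](CO)Oc2c(OC)cc([C@@H](OC(=O)c3ccccc3)[C@H](CO[Si](C)(C)C(C)(C)C)Oc3c(OC)cc([C@@H]4Oc5c(OC)cc(Br)cc5[C@H]4CO[Si](C)(C)C(C)(C)C)cc3OC)cc2OC)ccc1O | intermediate
30 | 29 with ring A O-TIPS and 9-OTIPS (7-OH free) | COc1cc([C@H](O)[C@H](CO[Si](C(C)C)(C(C)C)C(C)C)Oc2c(OC)cc([C@@H](OC(=O)c3ccccc3)[C@H](CO[Si](C)(C)C(C)(C)C)Oc3c(OC)cc([C@@H]4Oc5c(OC)cc(Br)cc5[C@H]4CO[Si](C)(C)C(C)(C)C)cc3OC)cc2OC)ccc1O[Si](C(C)C)(C(C)C)C(C)C | intermediate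
31 | 7R,7'R bis-benzoate (7R,8S and 7'R,8'S) | COc1cc([C@@H](OC(=O)c2ccccc2)[C@H](CO[Si](C(C)C)(C(C)C)C(C)C)Oc2c(OC)cc([C@@H](OC(=O)c3ccccc3)[C@H](CO[Si](C)(C)C(C)(C)C)Oc3c(OC)cc([C@@H]4Oc5c(OC)cc(Br)cc5[C@H]4CO[Si](C)(C)C(C)(C)C)cc3OC)cc2OC)ccc1O[Si](C(C)C)(C(C)C)C(C)C | intermediate
32 | 7R,7'R diol, silyl-protected aryl bromide | COc1cc([C@@H](O)[C@H](CO[Si](C(C)C)(C(C)C)C(C)C)Oc2c(OC)cc([C@@H](O)[C@H](CO[Si](C)(C)C(C)(C)C)Oc3c(OC)cc([C@@H]4Oc5c(OC)cc(Br)cc5[C@H]4CO[Si](C)(C)C(C)(C)C)cc3OC)cc2OC)ccc1O[Si](C(C)C)(C(C)C)C(C)C | intermediate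
33 | (E)-2-(3,3-diethoxyprop-1-en-1-yl)-4,4,5,5-tetramethyl-1,3,2-dioxaborolane | CCOC(OCC)/C=C/B1OC(C)(C)C(C)(C)O1 | starting material
34 | 32 with Br replaced by (E)-CH=CH–CH(OEt)2 (formed in the flask) | COc1cc([C@@H](O)[C@H](CO[Si](C(C)C)(C(C)C)C(C)C)Oc2c(OC)cc([C@@H](O)[C@H](CO[Si](C)(C)C(C)(C)C)Oc3c(OC)cc([C@@H]4Oc5c(OC)cc(/C=C/C(OCC)OCC)cc5[C@H]4CO[Si](C)(C)C(C)(C)C)cc3OC)cc2OC)ccc1O[Si](C(C)C)(C(C)C)C(C)C | intermediate
35 | silyl-protected E-enal (target with ring A O-TIPS, 9-OTIPS, 9'-OTBS, C3 CH2OTBS) | COc1cc([C@@H](O)[C@H](CO[Si](C(C)C)(C(C)C)C(C)C)Oc2c(OC)cc([C@@H](O)[C@H](CO[Si](C)(C)C(C)(C)C)Oc3c(OC)cc([C@@H]4Oc5c(OC)cc(/C=C/C=O)cc5[C@H]4CO[Si](C)(C)C(C)(C)C)cc3OC)cc2OC)ccc1O[Si](C(C)C)(C(C)C)C(C)C | intermediate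
36 | CNP0192639.1, (E)-3-{(2R,3S)-2-[4-({(1R,2S)-1,3-dihydroxy-1-[4-({(1R,2S)-1,3-dihydroxy-1-(4-hydroxy-3-methoxyphenyl)propan-2-yl}oxy)-3,5-dimethoxyphenyl]propan-2-yl}oxy)-3,5-dimethoxyphenyl]-3-(hydroxymethyl)-7-methoxy-2,3-dihydrobenzofuran-5-yl}prop-2-enal | COc1cc([C@@H](O)[C@H](CO)Oc2c(OC)cc([C@@H](O)[C@H](CO)Oc3c(OC)cc([C@@H]4Oc5c(OC)cc(/C=C/C=O)cc5[C@H]4CO)cc3OC)cc2OC)ccc1O | target

**Totals**
Total steps: 21. Longest linear sequence: 19 steps (from 1 through steps 1, 2 and 5–21); steps 3 and 4 form the side branch that joins at step 5.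

**Steps most likely to fail**

Step 6. The lithium enolate may expel the ring oxygen (opening to the chalcone phenoxide and reclosure), which erodes the C2 configuration or consumes material. Fallback, from 9: soft enolisation with Me3SiOTf and Et3N in CH2Cl2 at −40 °C should give the trimethylsilyl enol ether F1 without a free enolate. C-acylation of F1 with (CF3CO)2O brings the route back at 11, which is diazotised as before to 12.

Step 7. A 1,2-hydride shift from C2 to the carbene carbon (flavone) or carbene insertion into the O–H bond of methanol may compete with the aryl shift, or the cis-to-trans equilibration may stall. Fallback, from 9 and without a diazo compound: HC(OMe)3 with catalytic H2SO4 should convert 9 in the flask into its methyl enol ether F2, which PhI(OAc)2 attacks at C3. Loss of iodobenzene then drives the same shift of C4a from C4 to C3 (the known oxidative ring contraction of flavanones to methyl trans-2-aryl-2,3-dihydrobenzofuran-3-carboxylates), and the route is rejoined at 15.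

Step 14 (step 18 repeats the operation and shares the risk). The electron-rich benzylic oxyphosphonium may ionise, with partial loss of stereospecificity, or eliminate instead of undergoing clean SN2 inversion. Fallback, from 24: Dess–Martin oxidation should give the aryl ketone F3. Chelation-controlled reduction with Zn(BH4)2 in Et2O at −20 °C, which spares the imide, should give the erythro alcohol F4, and benzoylation with PhCOCl in pyridine brings the route back at 25.

**Further compounds**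
F1 | step 6 | (2R)-6-bromo-2-[3,5-dimethoxy-4-(methoxymethoxy)phenyl]-8-methoxy-4-(trimethylsilyloxy)-2H-chromene | COCOc1c(OC)cc([C@@H]2Oc3c(OC)cc(Br)cc3C(O[Si](C)(C)C)=C2)cc1OC
F2 | step 7 | (2R)-6-bromo-2-[3,5-dimethoxy-4-(methoxymethoxy)phenyl]-4,8-dimethoxy-2H-chromene | COCOc1c(OC)cc([C@@H]2Oc3c(OC)cc(Br)cc3C(OC)=C2)cc1OC
F3 | step 14 | 7'-ketone of 24 (8'S) | COc1cc(C(=O)[C@H](CO[Si](C)(C)C(C)(C)C)Oc2c(OC)cc([C@@H]3Oc4c(OC)cc(Br)cc4[C@H]3CO[Si](C)(C)C(C)(C)C)cc2OC)cc(OC)c1OCC(=O)N1[C@H](Cc2ccccc2)COC1=O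
F4 | step 14 | 7'R alcohol, C7' epimer of 24 (7'R,8'S) | COc1cc([C@@H](O)[C@H](CO[Si](C)(C)C(C)(C)C)Oc2c(OC)cc([C@@H]3Oc4c(OC)cc(Br)cc4[C@H]3CO[Si](C)(C)C(C)(C)C)cc2OC)cc(OC)c1OCC(=O)N1[C@H](Cc2ccccc2)COC1=O
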